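# Proposed synthesis of 5,3',5'-trihydroxy-6,7,2'-trimethoxyflavone (CNP0177690.0) by late ketone-directed C–H hydroxylation at C5

Remark on the chemistry: the target has no stereocenter, and the oxygen introduced in the key step is taken to arrive as an aryl trifluoroacetate that is cleaved during aqueous work-up.

Numbering used throughout:
- 1: 3,5-dibromo-2-hydroxybenzoic acid
- 2: its methyl ether methyl ester
- 3: the potassium salt of the dibromo methoxy acid (formed in the flask)
- 4: 3,5-dihydroxy-2-methoxybenzoic acid
- 5: its tribenzyl derivative (formed in the flask)
- 6: 3,5-bis(benzyloxy)-2-methoxybenzoic acid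
- 7: the acid chloride of 6
- 8: 2'-hydroxy-4',5'-dimethoxyacetophenone
- 9: the dilithium phenoxide-enolate of 8 (formed in the flask)
- 10: the 1,3-diketone
- 11: the dibenzyl flavone
- 12: the flavone diol
- 13: the flavone diacetate, substrate of the key step
- 14: its C5 trifluoroacetate (formed in the flask)
- 15: the C5 phenol diacetate
- 16: the target

## Analysis of the target

Compound 16 is a flavone: benzo ring A is fused to the 4-pyranone ring C, and aryl ring B is bonded to C2. Ring A carries a free hydroxyl at C5, methoxyls at C6 and C7 and hydrogen at C8. Ring B carries a methoxyl at C2' and free hydroxyls at C3' and C5'. The molecule has no stereocenter, so the only isomer problem is constitutional: six oxygens on two rings, three of them methylated and three free, in one fixed pattern. The sensitive parts are the three phenols on electron-rich rings, which are oxidised easily (especially as phenoxides in air), and the pyranone, which hot strong alkali opens and hydrogenation can reduce at C2=C3. The hard points are the three contiguous oxygens of ring A, of which only the one at C5 is free, and the 1,2,3,5-pattern of ring B, whose methoxyl sits between the biaryl bond and a free hydroxyl. The strategy rests on the position of the C5 hydroxyl, which lies peri to the C4 carbonyl of ring C. In a 6,7-dimethoxyflavone the C5–H bond is therefore the only C–H bond that can close a five-membered metallacycle (metal, carbonyl O, C4, C4a, C5) with the ketone oxygen. The ketone can thus direct a metal to that bond, and ring A can be brought in with only its two methoxyls.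

## Retrosynthetic reasoning

**16 from 15.** The last disconnection removes two acetyl groups from the ring B oxygens. The phenols of ring B are freed only at the very end because they would not survive the oxidant of the preceding step. The forward reaction is a mild transesterification that touches neither the methyl ethers nor the pyranone.

**15 from 13 (key disconnection).** The C5–O bond is cut, leaving the 6,7-dimethoxyflavone 13 with hydrogen at C5. Cutting here means the C5 oxygen never has to be told apart from the methyl ethers at C6 and C7, since it is simply not there until the end. The forward reaction has to oxidise one of five aromatic or vinylic C–H bonds (C5, C8, C3, C4', C6'). Chelation to the C4 carbonyl is what singles out C5, and the first-formed product 14 carries the new oxygen in acylated form.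

**13 from 12 and 12 from 11.** These two steps exchange the protecting groups of ring B. Acetates are wanted in the key step because they are stable to acid and make ring B electron-poor, but they would not survive the strongly basic assembly of the diketone. Benzyl ethers behave the opposite way. Two routine steps (hydrogenolysis, acetylation) are the price for using each group where it is safe.

**11 from 10.** The O1–C2 bond of ring C is cut. Forward, the phenol of 10 adds to the aroyl carbonyl and water is lost, which is the standard way to close a flavone and needs only catalytic acid.

**10 from 8 and 7.** The bond between the methyl carbon of the acetophenone (the future C3) and the aroyl carbon (the future C2) is cut. This is the convergent point: ring A comes complete in the purchased ketone 8, ring B in acid chloride 7. Forward, the dianion 9 of the ketone is acylated at carbon, and an acid chloride with an enolate is a coupling that tolerates the ortho methoxyl of ring B.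

**7 from 6 and 6 from 4.** The acid is activated as its chloride, and before that the two phenols of 4 are benzylated. The benzyl ester 5 that forms alongside is saponified in the same flask.

**4 from 2 and 2 from 1.** The two C–O bonds at the future C3' and C5' are traced back to C–Br bonds. The bromines of 1 serve as placeholders, so the oxygen that becomes the C2' methoxyl can be methylated while it is the only hydroxyl on the ring (1 to 2). Coupling with hydroxide then replaces both bromines and saponifies the ester on the way (through 3).

## Alternatives that were turned down

**Alternative 1: ring B by benzannulation.**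
- Disconnection: ring B is taken apart at C2'–C3', C3'–C4' and C5'–C6'. This leads back to diazoketone A1, a β-methoxy enone that already carries the complete trimethoxylated ring A/ring C bicycle, and to the silyloxyalkyne A2.
- Forward key step: Wolff rearrangement of A1 gives a vinylketene, which adds (2+2) to A2. The vinylcyclobutenone opens in a four-electron process to a dienylketene, and six-electron closure with tautomerisation gives phenol A3. The ketene carbon becomes C3' with its free hydroxyl and the alkyne brings the silylated C5' oxygen.
- For: the connectivity of the fragments sets the 1,2,3,5-pattern of ring B without ambiguity. The two ring B oxygens come out differentiated. No electron-rich arene has to face an oxidant late in the route, and on that point it is stronger than the chosen route.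
- Against: the differentiation of the two ring B oxygens is not needed, since both are free in 16. A1 is a polyfunctional diazoketone that must be assembled on a finished chromone (enol ether, diazo transfer), which takes several steps. The chromone chromophore competes for light in a photochemical Wolff step. A3 still carries a methyl ether at C5, so a selective demethylation and a desilylation remain.
- Comparison: the route is clearly longer than the chosen one. The chosen route takes ring B from a benzoic acid in which all oxygens are already placed and spends its risk on one step.

**Alternative 2: ring A by cyclobutenone ring expansion.**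
- Disconnection: the C4a–C5 bond, and with it ring A, leads back to cyclobutenone A4. In A4 a 2,3-dimethoxycyclobutenone is bonded through its sp3 carbon to C6 of a 2-aryl-4-pyranone.
- Forward key step: heating opens the four-membered ring to a vinylketene that is conjugated with the C5=C6 bond of the pyranone. Six-electron closure onto pyranone C5 and tautomerisation give A5. The ketene carbon ends as C5 with its free hydroxyl, and the two methoxyls of the small ring end at C6 and C7.
- For: the C5 hydroxyl appears as a free phenol with the right neighbours, with no oxidant and no demethylation. On that point it is stronger than the chosen route, whose key step must oxidise an electron-rich flavone. A5 needs only debenzylation to reach 16.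
- Against: A4 is not easy to reach. It needs a cyclobutenone that bears hydrogen at its sp3 carbon and a differently 2,6-disubstituted pyranone joined to it, in practice by cross-coupling of a metalated pyranone with a halocyclobutenone. Neither partner is available in one or two steps. The pyranone C5=C6 bond is part of a vinylogous ester and has to give up that conjugation in the electrocyclisation.
- Comparison: the uncertainty is spread over the preparation of A4 and the thermolysis. The chosen route builds both rings from purchasable aromatic compounds by routine steps.

**Alternative 3: aryl transfer to C2 of a preformed chromone.**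
- Disconnection: the C2–C1' bond leads back to chromone A6 and boronic acid A7.
- Forward key step: the aryl group of A7 is transferred to divalent palladium and adds across C2=C3 of A6. The palladium enolate is dehydrogenated in the same flask to flavone A8.
- For: it is the most convergent plan and forms a single C–C bond. Its end game, chelation-controlled removal of the C5 methyl group together with the benzyl groups, is shorter and more predictable than a C–H oxidation. In step count it is equal to or better than the chosen route.
- Against: A7 is electron-rich and ortho-substituted, which favours protodeboronation and slows the insertion. Three donor groups and the peri methoxyl deactivate the enone of A6. Making A7 needs an aryl halide with the full ring B pattern, so it costs about as much as acid 6 plus a borylation. The C5 oxygen enters as a methyl ether and must be singled out among four methyl ethers, and the boron chelate that activates it also activates its neighbour at C6.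
- Comparison: the chosen route joins the same two halves through an acid chloride and an enolate, which is insensitive to hindrance, and never has to distinguish the C5 oxygen from a methyl ether.

Key step: step 9

## Route

Step 1
Reactants: 1 3,5-dibromo-2-hydroxybenzoic acid
Product: 2 methyl 3,5-dibromo-2-methoxybenzoate
Conditions: MeI (3 equiv), K2CO3 (3 equiv), DMF, 50 °C
Reagents that add atoms: iodomethane, CI
Why: Williamson O-alkylation of the phenoxide and of the carboxylate; the phenol is the only hydroxyl on the ring at this stage, so the ether that becomes the C2' methoxyl is placed without any selectivity problem, while the two bromines mark the positions of the later hydroxyls.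

Step 2
Reactants: 2 methyl 3,5-dibromo-2-methoxybenzoate
Product: 4 3,5-dihydroxy-2-methoxybenzoic acid, via potassium 3,5-dibromo-2-methoxybenzoate 3 (not isolated)
Conditions: Pd2(dba)3 (2 mol %), tBuXPhos (8 mol %), KOH (8 equiv), 1,4-dioxane/H2O 1:1, 100 °C, argon; then aq. HCl, pH 2
Reagents that add atoms: potassium hydroxide, [K+].[OH-]
Why: Palladium-catalysed hydroxylation of aryl bromides with hydroxide and a bulky biarylphosphine; hydroxide first saponifies the ester to 3, then zerovalent palladium inserts into each C–Br bond, bromide is exchanged for hydroxide and C–O reductive elimination gives the phenoxide. The methyl ether and the carboxylate are inert, and acidification should give 4.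

Step 3
Reactants: 4 3,5-dihydroxy-2-methoxybenzoic acid
Product: 6 3,5-bis(benzyloxy)-2-methoxybenzoic acid, via benzyl 3,5-bis(benzyloxy)-2-methoxybenzoate 5 (not isolated)
Conditions: BnBr (3.5 equiv), K2CO3 (4 equiv), DMF, 60 °C; then 2 M aq. NaOH, MeOH/THF, 60 °C; aq. HCl
Reagents that add atoms: benzyl bromide, BrCc1ccccc1; sodium hydroxide, [Na+].[OH-]
Why: Williamson benzylation with excess halide alkylates both phenols and the carboxylate to 5; saponification of the crude benzyl ester then frees the acid, while the benzyl aryl ethers are stable to alkali.

Step 4
Reactants: 6 3,5-bis(benzyloxy)-2-methoxybenzoic acid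
Product: 7 3,5-bis(benzyloxy)-2-methoxybenzoyl chloride
Conditions: (COCl)2 (1.5 equiv), DMF (cat.), CH2Cl2, 0 °C to rt; evaporate, use crude
Reagents that add atoms: oxalyl chloride, ClC(=O)C(=O)Cl
Why: Acid chloride formation through the chloroiminium species from oxalyl chloride and catalytic DMF; benzyl and methyl aryl ethers tolerate the brief contact with HCl at room temperature, and the crude chloride is used at once.

Step 5
Reactants: 8 2'-hydroxy-4',5'-dimethoxyacetophenone; 7 3,5-bis(benzyloxy)-2-methoxybenzoyl chloride
Product: 10 1-[3,5-bis(benzyloxy)-2-methoxyphenyl]-3-(2-hydroxy-4,5-dimethoxyphenyl)propane-1,3-dione, via dilithium 4,5-dimethoxy-2-(1-oxidoethenyl)phenolate 9 (not isolated)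
Conditions: 8, LiN(SiMe3)2 (3.1 equiv), THF, −78 to −10 °C; then 7 in THF, −78 °C to rt; aq. HCl
Reagents that add atoms: none
Why: Claisen-type C-acylation of a ketone enolate, the one-flask variant of the Baker–Venkataraman diketone synthesis; two equivalents of base give the phenoxide-enolate 9, which attacks the acid chloride at carbon, and the third equivalent deprotonates the more acidic diketone so that it is not acylated again. Any aroyl ester formed at the phenoxide oxygen should be carried on to the same diketone by intramolecular acyl transfer under the basic conditions.

Step 6
Reactants: 10 1-[3,5-bis(benzyloxy)-2-methoxyphenyl]-3-(2-hydroxy-4,5-dimethoxyphenyl)propane-1,3-dione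
Product: 11 2-[3,5-bis(benzyloxy)-2-methoxyphenyl]-6,7-dimethoxy-4H-chromen-4-one
Conditions: TsOH·H2O (0.2 equiv), toluene, reflux, Dean–Stark
Reagents that add atoms: none
Why: Acid-catalysed cyclodehydration of an o-hydroxyaryl 1,3-diketone; the phenol adds to the aroyl carbonyl in a six-membered ring closure and loss of water gives the 4-pyranone ring C. A catalytic sulfonic acid with removal of water is mild enough for the benzyl ethers.

Step 7
Reactants: 11 2-[3,5-bis(benzyloxy)-2-methoxyphenyl]-6,7-dimethoxy-4H-chromen-4-one
Product: 12 2-(3,5-dihydroxy-2-methoxyphenyl)-6,7-dimethoxy-4H-chromen-4-one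
Conditions: H2 (1 atm), 10% Pd/C, THF/MeOH, rt
Reagents that add atoms: none
Why: Hydrogenolysis of benzyl aryl ethers over palladium; the C2=C3 bond of a flavone belongs to a cross-conjugated pyrone system and is reduced much more slowly than the benzylic C–O bonds are cleaved, so the reaction is stopped once two equivalents of hydrogen are taken up.

Step 8
Reactants: 12 2-(3,5-dihydroxy-2-methoxyphenyl)-6,7-dimethoxy-4H-chromen-4-one
Product: 13 5-(6,7-dimethoxy-4-oxo-4H-chromen-2-yl)-4-methoxy-1,3-phenylene diacetate
Conditions: Ac2O (3 equiv), pyridine, DMAP (cat.), CH2Cl2, rt
Reagents that add atoms: acetic anhydride, CC(=O)OC(C)=O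
Why: DMAP-catalysed O-acylation of phenols; the two acetates mask the phenols, which a trivalent iodine oxidant would otherwise turn into quinones, and they lower the electron density of ring B.

Step 9
Reactants: 13 5-(6,7-dimethoxy-4-oxo-4H-chromen-2-yl)-4-methoxy-1,3-phenylene diacetate
Product: 15 5-(5-hydroxy-6,7-dimethoxy-4-oxo-4H-chromen-2-yl)-4-methoxy-1,3-phenylene diacetate, via the C5 aryl trifluoroacetate 14 (not isolated)
Conditions: [RuCl2(p-cymene)]2 (5 mol %), PhI(OCOCF3)2 (2 equiv), CF3CO2H/(CF3CO)2O (3:1), 80 °C; evaporate; EtOAc/aq. NaHCO3, rt
Reagents that add atoms: [bis(trifluoroacetoxy)iodo]benzene, O=C(O[I](OC(=O)C(F)(F)F)c1ccccc1)C(F)(F)F (the trifluoroacetate oxygen may equally come from the solvent acid, OC(=O)C(F)(F)F)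
Why: This is the ketone-directed ruthenium-catalysed ortho C–H oxygenation of aryl ketones, a known reaction type that has been used at C5 of flavones. Chloride on the divalent ruthenium of [RuCl2(p-cymene)]2 is exchanged for trifluoroacetate, the metal binds the C4 carbonyl oxygen, and a carboxylate-assisted concerted metalation–deprotonation cleaves C5–H to a five-membered ruthenacycle (Ru, O, C4, C4a, C5). PhI(OCOCF3)2 oxidises this to tetravalent ruthenium carrying trifluoroacetate, and C–O reductive elimination gives the aryl trifluoroacetate 14 and returns divalent ruthenium. The anhydride keeps the medium dry and the new oxygen acylated, so no free phenol is exposed to the oxidant; at work-up water cleaves the trifluoroacetate to 15, whose hydroxyl is then hydrogen-bonded to the C4 carbonyl, while the two aryl acetates survive the brief bicarbonate wash. No ring closes and no stereocenter forms. The step needs C5 to react in preference to C8, C3, C4' and C6': only C5–H can reach a metal held on the carbonyl oxygen through a five-membered ring, since C3–H would need a four-membered ring and C8–H and ring B are out of reach. Undirected attack by the iodine oxidant should be slow because the two acyloxy groups deactivate ring B and the carbonyl deactivates ring A. The C6 methoxyl next to C5 hinders the metalation somewhat, which is why a higher catalyst loading is proposed.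

Step 10
Reactants: 15 5-(5-hydroxy-6,7-dimethoxy-4-oxo-4H-chromen-2-yl)-4-methoxy-1,3-phenylene diacetate
Product: 16 2-(3,5-dihydroxy-2-methoxyphenyl)-5-hydroxy-6,7-dimethoxy-4H-chromen-4-one
Conditions: K2CO3 (0.3 equiv), MeOH (degassed), rt, argon; then aq. NH4Cl
Reagents that add atoms: none
Why: Base-catalysed transesterification (Zemplén-type methanolysis) of aryl acetates; phenoxides are good leaving groups, so catalytic carbonate at room temperature should suffice, the methyl ethers and the pyranone are not touched, and exclusion of air protects the electron-rich triphenol.

## Compound list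

1 | 3,5-dibromo-2-hydroxybenzoic acid | O=C(O)c1cc(Br)cc(Br)c1O | starting material
2 | methyl 3,5-dibromo-2-methoxybenzoate | COC(=O)c1cc(Br)cc(Br)c1OC | intermediate
3 | potassium 3,5-dibromo-2-methoxybenzoate (formed in the flask in step 2) | COc1c(Br)cc(Br)cc1C(=O)[O-].[K+] | intermediate
4 | 3,5-dihydroxy-2-methoxybenzoic acid | COc1c(O)cc(O)cc1C(=O)O | intermediate
5 | benzyl 3,5-bis(benzyloxy)-2-methoxybenzoate (formed in the flask in step 3) | COc1c(OCc2ccccc2)cc(OCc2ccccc2)cc1C(=O)OCc1ccccc1 | intermediate
6 | 3,5-bis(benzyloxy)-2-methoxybenzoic acid | COc1c(OCc2ccccc2)cc(OCc2ccccc2)cc1C(=O)O | intermediate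
7 | 3,5-bis(benzyloxy)-2-methoxybenzoyl chloride | COc1c(OCc2ccccc2)cc(OCc2ccccc2)cc1C(=O)Cl | intermediate
8 | 2'-hydroxy-4',5'-dimethoxyacetophenone | CC(=O)c1cc(OC)c(OC)cc1O | starting material
9 | dilithium 4,5-dimethoxy-2-(1-oxidoethenyl)phenolate (formed in the flask in step 5) | [Li+].[Li+].C=C([O-])c1cc(OC)c(OC)cc1[O-] | intermediate
10 | 1-[3,5-bis(benzyloxy)-2-methoxyphenyl]-3-(2-hydroxy-4,5-dimethoxyphenyl)propane-1,3-dione | COc1cc(O)c(C(=O)CC(=O)c2cc(OCc3ccccc3)cc(OCc3ccccc3)c2OC)cc1OC | intermediate
11 | 2-[3,5-bis(benzyloxy)-2-methoxyphenyl]-6,7-dimethoxy-4H-chromen-4-one | COc1cc2oc(-c3cc(OCc4ccccc4)cc(OCc4ccccc4)c3OC)cc(=O)c2cc1OC | intermediate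
12 | 2-(3,5-dihydroxy-2-methoxyphenyl)-6,7-dimethoxy-4H-chromen-4-one | COc1cc2oc(-c3cc(O)cc(O)c3OC)cc(=O)c2cc1OC | intermediate
13 | 5-(6,7-dimethoxy-4-oxo-4H-chromen-2-yl)-4-methoxy-1,3-phenylene diacetate | COc1cc2oc(-c3cc(OC(C)=O)cc(OC(C)=O)c3OC)cc(=O)c2cc1OC | intermediate
14 | 5-[6,7-dimethoxy-4-oxo-5-(trifluoroacetoxy)-4H-chromen-2-yl]-4-methoxy-1,3-phenylene diacetate (formed in the flask in step 9) | COc1cc2oc(-c3cc(OC(C)=O)cc(OC(C)=O)c3OC)cc(=O)c2c(OC(=O)C(F)(F)F)c1OC | intermediate
15 | 5-(5-hydroxy-6,7-dimethoxy-4-oxo-4H-chromen-2-yl)-4-methoxy-1,3-phenylene diacetate | COc1cc2oc(-c3cc(OC(C)=O)cc(OC(C)=O)c3OC)cc(=O)c2c(O)c1OC | intermediate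
16 | 2-(3,5-dihydroxy-2-methoxyphenyl)-5-hydroxy-6,7-dimethoxy-4H-chromen-4-one | COc1cc2oc(-c3cc(O)cc(O)c3OC)cc(=O)c2c(O)c1OC | target

## Step count and least certain steps

Total: 10 steps. Longest linear sequence: 10 steps (1 to 16); ketone 8 is purchased and enters in step 5.

**Step 9 (key step).**
- What may go wrong: undirected oxidation of the electron-rich ring A by the trivalent iodine reagent (trifluoroacetoxylation at C8 or oxidative coupling), over-oxidation of the newly oxygenated ring once its trifluoroacetate is lost, acetate-directed oxygenation of ring B, or slow metalation because C5 is flanked by the C6 methoxyl. All follow from running an oxidation on a flavone with five oxygen substituents.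
- Fallback: bring the C5 oxygen in from the start as a methyl ether and remove it by chelation. The fallback sets out from acid chloride 7. Purchased 2'-hydroxy-4',5',6'-trimethoxyacetophenone F1 would be turned into its dianion with LiN(SiMe3)2 and acylated with 7, as in step 5, to give 1-[3,5-bis(benzyloxy)-2-methoxyphenyl]-3-(6-hydroxy-2,3,4-trimethoxyphenyl)propane-1,3-dione F2. Cyclodehydration as in step 6 would give 2-[3,5-bis(benzyloxy)-2-methoxyphenyl]-5,6,7-trimethoxy-4H-chromen-4-one F3, which is the same compound as A8. BCl3 with pentamethylbenzene as cation scavenger (CH2Cl2, −78 to 0 °C) should then cleave both benzyl ethers and, through the boron chelate with the C4 carbonyl, the C5 methyl ether alone. The fallback comes back to the route at 16.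

**Step 2.**
- What may go wrong: incomplete coupling at the bromide next to the methoxyl, hydrodebromination, diaryl ether formation between a phenoxide and a remaining bromide, or air oxidation of the electron-rich dihydroxy acid in hot alkali.
- Fallback: borylation and oxidation in place of direct hydroxylation. The fallback sets out from 2. Miyaura borylation (B2pin2, Pd(dppf)Cl2, KOAc, 1,4-dioxane, 90 °C) would give methyl 2-methoxy-3,5-bis(4,4,5,5-tetramethyl-1,3,2-dioxaborolan-2-yl)benzoate F4. Oxidation with NaBO3·4H2O in THF/H2O would give methyl 3,5-dihydroxy-2-methoxybenzoate F5. Benzylation (BnBr, K2CO3, DMF) would give methyl 3,5-bis(benzyloxy)-2-methoxybenzoate F6, and saponification (LiOH, THF/MeOH/H2O) returns to the route at 6.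

**Step 5.**
- What may go wrong: acylation at the phenoxide oxygen without the subsequent acyl shift, double acylation, or consumption of the acid chloride by the amide base, each of which lowers conversion to the diketone.
- Fallback: the stepwise Baker–Venkataraman sequence. The fallback sets out from 8 and 7. Esterification in pyridine with catalytic DMAP would give 2-acetyl-4,5-dimethoxyphenyl 3,5-bis(benzyloxy)-2-methoxybenzoate F7. Treatment with KOH in pyridine at 50 °C would move the aroyl group from oxygen to the enolate carbon and return to the route at 10.

**Step 7.**
- What may go wrong: reduction of the C2=C3 bond to the flavanone on prolonged hydrogenation, or slow debenzylation because the flavone is poorly soluble.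
- Fallback: Lewis-acid cleavage in place of hydrogenolysis. The fallback sets out from 11: BCl3 with pentamethylbenzene in CH2Cl2 at −78 °C should remove both benzyl groups without touching the double bond or the unchelated methyl ethers, and it comes back to the route at 12 without any new intermediate.

## Further compounds

F1 | step 9 | 2'-hydroxy-4',5',6'-trimethoxyacetophenone | CC(=O)c1c(O)cc(OC)c(OC)c1OC
F2 | step 9 | 1-[3,5-bis(benzyloxy)-2-methoxyphenyl]-3-(6-hydroxy-2,3,4-trimethoxyphenyl)propane-1,3-dione | COc1cc(O)c(C(=O)CC(=O)c2cc(OCc3ccccc3)cc(OCc3ccccc3)c2OC)c(OC)c1OC
F3 | step 9 | 2-[3,5-bis(benzyloxy)-2-methoxyphenyl]-5,6,7-trimethoxy-4H-chromen-4-one | COc1cc2oc(-c3cc(OCc4ccccc4)cc(OCc4ccccc4)c3OC)cc(=O)c2c(OC)c1OC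
F4 | step 2 | methyl 2-methoxy-3,5-bis(4,4,5,5-tetramethyl-1,3,2-dioxaborolan-2-yl)benzoate | COC(=O)c1cc(B2OC(C)(C)C(C)(C)O2)cc(B2OC(C)(C)C(C)(C)O2)c1OC
F5 | step 2 | methyl 3,5-dihydroxy-2-methoxybenzoate | COC(=O)c1cc(O)cc(O)c1OC
F6 | step 2 | methyl 3,5-bis(benzyloxy)-2-methoxybenzoate | COC(=O)c1cc(OCc2ccccc2)cc(OCc2ccccc2)c1OC
F7 | step 5 | 2-acetyl-4,5-dimethoxyphenyl 3,5-bis(benzyloxy)-2-methoxybenzoate | CC(=O)c1cc(OC)c(OC)cc1OC(=O)c1cc(OCc2ccccc2)cc(OCc2ccccc2)c1OC
F0 | step 7 | none | none
A1 | alternative 1 | 1-diazo-4-methoxy-3-(5,6,7-trimethoxy-4-oxo-4H-chromen-2-yl)but-3-en-2-one | COC=C(C(=O)C=[N+]=[N-])c1cc(=O)c2c(OC)c(OC)c(OC)cc2o1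
A2 | alternative 1 | (triisopropylsilyloxy)ethyne | C#CO[Si](C(C)C)(C(C)C)C(C)C
A3 | alternative 1 | 2-[3-hydroxy-2-methoxy-5-(triisopropylsilyloxy)phenyl]-5,6,7-trimethoxy-4H-chromen-4-one | COc1cc2oc(-c3cc(O[Si](C(C)C)(C(C)C)C(C)C)cc(O)c3OC)cc(=O)c2c(OC)c1OC
A4 | alternative 2 | 4-{6-[3,5-bis(benzyloxy)-2-methoxyphenyl]-4-oxo-4H-pyran-2-yl}-2,3-dimethoxycyclobut-2-en-1-one | COC1=C(OC)C(c2cc(=O)cc(-c3cc(OCc4ccccc4)cc(OCc4ccccc4)c3OC)o2)C1=O
A5 | alternative 2 | 2-[3,5-bis(benzyloxy)-2-methoxyphenyl]-5-hydroxy-6,7-dimethoxy-4H-chromen-4-one | COc1cc2oc(-c3cc(OCc4ccccc4)cc(OCc4ccccc4)c3OC)cc(=O)c2c(O)c1OC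
A6 | alternative 3 | 5,6,7-trimethoxy-4H-chromen-4-one | COc1cc2occc(=O)c2c(OC)c1OC
A7 | alternative 3 | [3,5-bis(benzyloxy)-2-methoxyphenyl]boronic acid | COc1c(OCc2ccccc2)cc(OCc2ccccc2)cc1B(O)O
A8 | alternative 3 | 2-[3,5-bis(benzyloxy)-2-methoxyphenyl]-5,6,7-trimethoxy-4H-chromen-4-one | COc1cc2oc(-c3cc(OCc4ccccc4)cc(OCc4ccccc4)c3OC)cc(=O)c2c(OC)c1OC
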